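**Retrosynthetic overview**

1. The target (eudesmane numbering, 1R,2S,5R,7S,9S,10S) is reached from α-ketol enone 15 by adjusting the esters, dehydrating the C11 carbinol and removing the C14 silyl group. Enone 15 comes from the C4 vinylogous ester 13 by Stork–Danheiser methyl addition and transposition.
2. 13 comes from the bicyclic ene-dione 11 by two hydroxyl-directed reductions (H-5, then the C1 carbonyl). 11 is the [4+2] adduct of the flat vinyl-p-quinone 8 and a vinyl–O two-carbon unit; this step forms C7–C8 and C9–C10.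
3. Enabling feature: ring A (C1–C5, C10) carries oxygen at C1 and C2 and an sp2 carbon C4 para to C1, which is the pattern of a 2-methoxy-1,4-benzoquinone. Its C10=C5 bond, extended by a C6=C7 vinyl group, is an electron-poor diene. The C14 substituent on C10 blocks re-aromatisation, and the 7β/9β/10α(C14) pattern of ring B is the endo/"outside" pattern of a Diels–Alder adduct.
4. 8 comes from 1-bromo-2,4,5-trimethoxybenzene by ortho-lithiation/formylation, Heck coupling with 2-methylbut-3-en-2-ol and CAN oxidation.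
5. Ring order: ring A is present from the start as the arene; ring B (C5–C10) is the only ring formed, in step 6.

Key step: step 6

Remarks: Eudesmane numbering is used for all bicyclic compounds (ring A C1–C5, C10; ring B C5–C10; C11–C13 side chain on C7; C14 on C10; C15 on C4). α is the face carrying C14, β the opposite face (H-5, the C7 side chain and O-9 in the target). The ester on O-1 is read as tiglate (E). Compounds 1, 6 and 9 are taken as commercially available.

**Step 1**
Reactants: 1 1-bromo-2,4,5-trimethoxybenzene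
Product: 3 2-bromo-3,5,6-trimethoxybenzaldehyde, via aryllithium 2 (not isolated)
Conditions: LDA, THF, −78 °C; then DMF, −78 to −40 °C; aq. NH4Cl
Reagents that add atoms: N,N-dimethylformamide, CN(C)C=O
Why: Directed ortho-lithiation and formylation: LDA should remove the ring proton flanked by Br and OMe (the most acidic one; an amide base does not exchange the bromide, and the ortho-bromo aryllithium is stable at −78 °C), and DMF formylates the aryllithium; no stereocenter.

**Step 2**
Reactants: 3 2-bromo-3,5,6-trimethoxybenzaldehyde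
Product: 4 (2-bromo-3,5,6-trimethoxyphenyl)methanol
Conditions: NaBH4, MeOH, 0 °C
Reagents that add atoms: none
Why: Borohydride reduction of an aryl aldehyde; no stereocenter.

**Step 3**
Reactants: 4 (2-bromo-3,5,6-trimethoxyphenyl)methanol
Product: 5 [(2-bromo-3,5,6-trimethoxyphenyl)methoxy](tert-butyl)diphenylsilane
Conditions: TBDPSCl, imidazole, DMF, rt
Reagents that add atoms: tert-butyl(chloro)diphenylsilane, CC(C)(C)[Si](Cl)(c1ccccc1)c1ccccc1
Why: Silylation of a primary alcohol; the TBDPS ether should survive CAN, dilute acid, organocerium and hydride reagents and can be removed last without touching the esters.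

**Step 4**
Reactants: 5 [(2-bromo-3,5,6-trimethoxyphenyl)methoxy](tert-butyl)diphenylsilane; 6 2-methylbut-3-en-2-ol
Product: 7 (E)-4-[2-({[tert-butyl(diphenyl)silyl]oxy}methyl)-3,4,6-trimethoxyphenyl]-2-methylbut-3-en-2-ol
Conditions: Pd2(dba)3 (2.5 mol %), P(t-Bu)3·HBF4 (10 mol %), Cy2NMe, 1,4-dioxane, 90 °C
Reagents that add atoms: none
Why: Mizoroki–Heck arylation with a bulky electron-rich phosphine for the hindered, electron-rich aryl bromide; β-hydride elimination is possible only towards the aryl-bearing carbon (the carbinol carbon is quaternary), so the (E)-styrene should form.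

**Step 5**
Reactants: 7 (E)-4-[2-({[tert-butyl(diphenyl)silyl]oxy}methyl)-3,4,6-trimethoxyphenyl]-2-methylbut-3-en-2-ol
Product: 8 3-({[tert-butyl(diphenyl)silyl]oxy}methyl)-2-[(E)-3-hydroxy-3-methylbut-1-en-1-yl]-5-methoxycyclohexa-2,5-diene-1,4-dione
Conditions: CAN (2.5 equiv), MeCN/H2O, 0 °C, 15 min; used at once
Reagents that add atoms: water, O
Why: CAN oxidative demethylation of the only para-dimethoxy pair gives the p-quinone and leaves the third methoxy group as the C2 enol ether; the vinylquinone is not stored, to limit dimerisation.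

**Step 6**
Reactants: 8 3-({[tert-butyl(diphenyl)silyl]oxy}methyl)-2-[(E)-3-hydroxy-3-methylbut-1-en-1-yl]-5-methoxycyclohexa-2,5-diene-1,4-dione; 9 trimethyl(vinyloxy)silane
Product: 11 14-(tert-butyldiphenylsilyloxy)-9β,11-dihydroxy-2-methoxy-15-noreudesma-2,5-diene-1,4-dione (7β side chain C(CH3)2OH, 9β-OH, 10α-CH2OSi), via TMS ether adduct 10 (not isolated)
Conditions: [Cu((S,S)-t-Bu-box)](SbF6)2 (10 mol %), 9 (3 equiv), 4 Å MS, CH2Cl2, −78 to −40 °C; then PPTS, MeOH, 0 °C
Reagents that add atoms: none
Why: Proposed new method: the chiral Cu(II) Lewis acid chelates the C1 carbonyl and the C2 methoxy oxygen, which lowers the LUMO of the vinylquinone so that its C10=C5–C6=C7 diene adds the enol ether in an inverse-electron-demand, asynchronous [4+2] cycloaddition (C8 bonds to the vinylogous acceptor carbon C7, then the oxygen-bearing C9 closes on C10). The closest known reaction types are the thermal Diels–Alder reaction of vinyl-1,4-benzoquinones with enol ethers and chiral-Lewis-acid-promoted cycloadditions of 2-alkoxy-1,4-benzoquinones with electron-rich alkenes; a catalytic enantioselective version that creates a quaternary carbon on a 3-substituted vinylquinone has not been shown. Ring B (C5–C10) is the only ring closed, in the [4+2] mode, and its new C5=C6 double bond is exocyclic to ring A. C7 and C10 are set by suprafacial addition to the diene, in which the E geometry of C6=C7 and the ring-enforced geometry of C10=C5 place C11 and C1 "outside" and hence cis, with C14 trans to them; C9 is set by the endo orientation of the silyloxy group, which puts O-9 cis to C11; the absolute sense is set by the ligand, whose tert-butyl group beside the bound C1 carbonyl should screen one face of C10 (the (S,S) ligand is proposed; its antipode is equally available should the sense prove opposite). The step needs attack at C7/C10 rather than at C3 or a carbonyl oxygen (C3 is the electron-rich β-carbon of the C2 enol ether, and C5 and C10 are fully substituted), and it needs a product that cannot re-aromatise (secured by the C14 substituent on C10).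

**Step 7**
Reactants: 11 14-(tert-butyldiphenylsilyloxy)-9β,11-dihydroxy-2-methoxy-15-noreudesma-2,5-diene-1,4-dione
Product: 12 14-(tert-butyldiphenylsilyloxy)-9β,11-dihydroxy-2-methoxy-15-nor-5βH-eudesm-2-ene-1,4-dione (trans-fused)
Conditions: [Ir(cod)(PCy3)(py)]PF6 (10 mol %), H2 (1 atm), CH2Cl2, 0 °C to rt
Reagents that add atoms: none
Why: Hydroxyl-directed homogeneous hydrogenation: the cationic iridium catalyst should bind the homoallylic 9β- and 11-hydroxyls and deliver H2 to the β face of C5=C6, which sets H-5 β (trans ring fusion); the push–pull C2=C3 enol ether should not be reduced.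

**Step 8**
Reactants: 12 14-(tert-butyldiphenylsilyloxy)-9β,11-dihydroxy-2-methoxy-15-nor-5βH-eudesm-2-ene-1,4-dione
Product: 13 14-(tert-butyldiphenylsilyloxy)-1α,9β,11-trihydroxy-2-methoxy-15-nor-5βH-eudesm-2-en-4-one
Conditions: Me4NBH(OAc)3, MeCN/AcOH, −30 °C
Reagents that add atoms: none
Why: Evans–Saksena directed reduction: the triacetoxyborohydride exchanges onto the 9β-hydroxyl and transfers hydride intramolecularly to the β face of the C1 carbonyl, which should give the 1α-alcohol (1,3-anti to O-9); the C4 vinylogous ester carbonyl has no β-hydroxyl and stays, and the acidic medium avoids retro-aldol opening of the β-hydroxy ketone.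

**Step 9**
Reactants: 13 14-(tert-butyldiphenylsilyloxy)-1α,9β,11-trihydroxy-2-methoxy-15-nor-5βH-eudesm-2-en-4-one
Product: 15 14-(tert-butyldiphenylsilyloxy)-1α,9β,11-trihydroxy-5βH-eudesm-3-en-2-one, via tertiary carbinol 14 (not isolated)
Conditions: MeLi/CeCl3 (6 equiv each), THF, −78 °C; then 1 M aq. HCl, THF, 0 °C
Reagents that add atoms: methyllithium, [Li]C; water, O
Why: Stork–Danheiser alkylative carbonyl transposition: the organocerium reagent should add 1,2 to the C4 vinylogous ester carbonyl without enolising C5, and dilute acid hydrolyses the enol ether with loss of the tertiary hydroxyl, which moves the carbonyl to C2 and creates C3=C4 carrying the new methyl group (C15); no stereocenter is formed.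

**Step 10**
Reactants: 15 14-(tert-butyldiphenylsilyloxy)-1α,9β,11-trihydroxy-5βH-eudesm-3-en-2-one
Product: 16 1α-tigloyloxy-14-(tert-butyldiphenylsilyloxy)-9β,11-dihydroxy-5βH-eudesm-3-en-2-one
Conditions: tigloyl chloride (1.2 equiv), pyridine, DMAP (cat.), CH2Cl2, −20 to 0 °C
Reagents that add atoms: (E)-2-methylbut-2-enoyl chloride, C/C=C(\C)C(=O)Cl
Why: Site-selective acylation: the equatorial α-ketol hydroxyl at C1 should react in preference to the axial neopentyl 9β-hydroxyl (syn-axial to the C7 side chain) and the tertiary C11 hydroxyl.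

**Step 11**
Reactants: 16 1α-tigloyloxy-14-(tert-butyldiphenylsilyloxy)-9β,11-dihydroxy-5βH-eudesm-3-en-2-one
Product: 17 1α-tigloyloxy-14-(tert-butyldiphenylsilyloxy)-5βH-eudesm-3-ene-2α,9β,11-triol
Conditions: NaBH4, CeCl3·7H2O, MeOH, −78 to −40 °C; AcOH quench
Reagents that add atoms: none
Why: Luche 1,2-reduction of the enone: hydride should attack C2 from the β face because the α face is screened by the syn-axial C10 CH2OSi group (as in 2-oxo steroids), giving the 2α (pseudoaxial) alcohol cis to the 1α-ester; the conjugated ester is not reduced.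

**Step 12**
Reactants: 17 1α-tigloyloxy-14-(tert-butyldiphenylsilyloxy)-5βH-eudesm-3-ene-2α,9β,11-triol
Product: 18 2α,9β-diacetoxy-1α-tigloyloxy-14-(tert-butyldiphenylsilyloxy)-5βH-eudesm-3-en-11-ol
Conditions: Ac2O, pyridine, DMAP (cat.), CH2Cl2, rt
Reagents that add atoms: acetic anhydride, CC(=O)OC(C)=O
Why: Acetylation of the two secondary alcohols (DMAP catalysis for the hindered 9β-hydroxyl); the tertiary C11 alcohol reacts much more slowly and should stay free.

**Step 13**
Reactants: 18 2α,9β-diacetoxy-1α-tigloyloxy-14-(tert-butyldiphenylsilyloxy)-5βH-eudesm-3-en-11-ol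
Product: 19 2α,9β-diacetoxy-1α-tigloyloxy-14-(tert-butyldiphenylsilyloxy)-5βH-eudesma-3,11-diene
Conditions: Burgess reagent, benzene, 50 °C
Reagents that add atoms: none
Why: Burgess dehydration (syn elimination through the sulfamate ester) of the only free hydroxyl: six methyl hydrogens against one hindered ring hydrogen at C7 should favour the isopropenyl isomer over the isopropylidene isomer; C7 is not epimerisable.

**Step 14**
Reactants: 19 2α,9β-diacetoxy-1α-tigloyloxy-14-(tert-butyldiphenylsilyloxy)-5βH-eudesma-3,11-diene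
Product: 20 2α,9β-diacetoxy-1α-tigloyloxy-5βH-eudesma-3,11-dien-14-ol (target, CNP0267061.1)
Conditions: HF·pyridine, pyridine, THF, 0 °C to rt
Reagents that add atoms: none
Why: Fluoride cleavage of the neopentyl TBDPS ether under buffered, mildly acidic conditions that should not promote acyl migration to the freed primary alcohol or ionise the allylic acetate.

**Compound list**

1 | 1-bromo-2,4,5-trimethoxybenzene | COc1cc(OC)c(OC)cc1Br | starting material
2 | (2-bromo-3,5,6-trimethoxyphenyl)lithium (not isolated) | COc1cc(OC)c(OC)c([Li])c1Br | intermediate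
3 | 2-bromo-3,5,6-trimethoxybenzaldehyde | COc1cc(OC)c(OC)c(C=O)c1Br | intermediate
4 | (2-bromo-3,5,6-trimethoxyphenyl)methanol | COc1cc(OC)c(OC)c(CO)c1Br | intermediate
5 | [(2-bromo-3,5,6-trimethoxyphenyl)methoxy](tert-butyl)diphenylsilane | COc1cc(OC)c(OC)c(CO[Si](c2ccccc2)(c2ccccc2)C(C)(C)C)c1Br | intermediate
6 | 2-methylbut-3-en-2-ol | C=CC(C)(C)O | starting material
7 | (E)-4-[2-({[tert-butyl(diphenyl)silyl]oxy}methyl)-3,4,6-trimethoxyphenyl]-2-methylbut-3-en-2-ol | COc1cc(OC)c(OC)c(CO[Si](c2ccccc2)(c2ccccc2)C(C)(C)C)c1/C=C/C(C)(C)O | intermediate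
8 | 3-({[tert-butyl(diphenyl)silyl]oxy}methyl)-2-[(E)-3-hydroxy-3-methylbut-1-en-1-yl]-5-methoxycyclohexa-2,5-diene-1,4-dione | COC1=CC(=O)C(/C=C/C(C)(C)O)=C(CO[Si](c2ccccc2)(c2ccccc2)C(C)(C)C)C1=O | intermediate
9 | trimethyl(vinyloxy)silane | C=CO[Si](C)(C)C | starting material
10 | 9β-O-trimethylsilyl ether of 11 (not isolated) | CC(C)(O)[C@@H]1C[C@H](O[Si](C)(C)C)[C@@]2(CO[Si](c3ccccc3)(c3ccccc3)C(C)(C)C)C(=C1)C(=O)C=C(OC)C2=O | intermediate
11 | 14-(tert-butyldiphenylsilyloxy)-9β,11-dihydroxy-2-methoxy-15-noreudesma-2,5-diene-1,4-dione | CC(C)(O)[C@@H]1C[C@H](O)[C@@]2(CO[Si](c3ccccc3)(c3ccccc3)C(C)(C)C)C(=C1)C(=O)C=C(OC)C2=O | intermediate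
12 | 14-(tert-butyldiphenylsilyloxy)-9β,11-dihydroxy-2-methoxy-15-nor-5βH-eudesm-2-ene-1,4-dione | CC(C)(O)[C@@H]1C[C@H](O)[C@@]2(CO[Si](c3ccccc3)(c3ccccc3)C(C)(C)C)[C@H](C1)C(=O)C=C(OC)C2=O | intermediate
13 | 14-(tert-butyldiphenylsilyloxy)-1α,9β,11-trihydroxy-2-methoxy-15-nor-5βH-eudesm-2-en-4-one | CC(C)(O)[C@@H]1C[C@H](O)[C@@]2(CO[Si](c3ccccc3)(c3ccccc3)C(C)(C)C)[C@H](C1)C(=O)C=C(OC)[C@@H]2O | intermediate
14 | 14-(tert-butyldiphenylsilyloxy)-2-methoxy-5βH-eudesm-2-ene-1α,4,9β,11-tetrol, C4 configuration not defined (not isolated) | CC(C)(O)[C@@H]1C[C@H](O)[C@@]2(CO[Si](c3ccccc3)(c3ccccc3)C(C)(C)C)[C@H](C1)C(C)(O)C=C(OC)[C@@H]2O | intermediate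
15 | 14-(tert-butyldiphenylsilyloxy)-1α,9β,11-trihydroxy-5βH-eudesm-3-en-2-one | CC(C)(O)[C@@H]1C[C@H](O)[C@@]2(CO[Si](c3ccccc3)(c3ccccc3)C(C)(C)C)[C@H](C1)C(C)=CC(=O)[C@@H]2O | intermediate
16 | 1α-tigloyloxy-14-(tert-butyldiphenylsilyloxy)-9β,11-dihydroxy-5βH-eudesm-3-en-2-one | CC(C)(O)[C@@H]1C[C@H](O)[C@@]2(CO[Si](c3ccccc3)(c3ccccc3)C(C)(C)C)[C@H](C1)C(C)=CC(=O)[C@@H]2OC(=O)/C(C)=C/C | intermediate
17 | 1α-tigloyloxy-14-(tert-butyldiphenylsilyloxy)-5βH-eudesm-3-ene-2α,9β,11-triol | CC(C)(O)[C@@H]1C[C@H](O)[C@@]2(CO[Si](c3ccccc3)(c3ccccc3)C(C)(C)C)[C@H](C1)C(C)=C[C@H](O)[C@@H]2OC(=O)/C(C)=C/C | intermediate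
18 | 2α,9β-diacetoxy-1α-tigloyloxy-14-(tert-butyldiphenylsilyloxy)-5βH-eudesm-3-en-11-ol | CC(C)(O)[C@@H]1C[C@H](OC(C)=O)[C@@]2(CO[Si](c3ccccc3)(c3ccccc3)C(C)(C)C)[C@H](C1)C(C)=C[C@H](OC(C)=O)[C@@H]2OC(=O)/C(C)=C/C | intermediate
19 | 2α,9β-diacetoxy-1α-tigloyloxy-14-(tert-butyldiphenylsilyloxy)-5βH-eudesma-3,11-diene | C=C(C)[C@@H]1C[C@H](OC(C)=O)[C@@]2(CO[Si](c3ccccc3)(c3ccccc3)C(C)(C)C)[C@H](C1)C(C)=C[C@H](OC(C)=O)[C@@H]2OC(=O)/C(C)=C/C | intermediate
20 | 2α,9β-diacetoxy-1α-tigloyloxy-5βH-eudesma-3,11-dien-14-ol, (1R,2S,5R,7S,9S,10S) | C=C(C)[C@@H]1C[C@H](OC(C)=O)[C@@]2(CO)[C@H](C1)C(C)=C[C@H](OC(C)=O)[C@@H]2OC(=O)/C(C)=C/C | target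

**Summary**

Total step count: 14. Longest linear sequence: 14 steps (1 to 20).

Steps most likely to fail:

1. Step 6 (Proposed new method). The enantiofacial discrimination may be weak because the first bond forms at C7, remote from the bound ligand. The Lewis acid may also divert the reaction into a stepwise collapse (proton or silyl transfer to an open-chain 1,6-adduct) instead of ring closure. The fallback uses known chemistry, sets out from 8 and 9 and returns at 11. The uncatalysed thermal vinylquinone Diels–Alder reaction (9 in excess, toluene, 40–60 °C, BHT) gives the racemic silyl ether, that is 10 together with its enantiomer, ent-10 F1. Methanolysis (PPTS, MeOH) gives the racemic adduct, 11 together with ent-11 F2. The enantiomers are separated by preparative chromatography on a chiral stationary phase, and 11 re-enters the route at step 7.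

2. Step 10. Acylation may occur at the wrong hydroxyl, or the tigloyl group may migrate to O-2 after step 11. The fallback sets out from 15 and returns at 18. Luche reduction of 15 (as in step 11) is done first and gives the 1α,2α-cis-diol, tetraol F3. Trimethyl orthoacetate with CSA closes a five-membered cyclic orthoacetate on the cis-diol only, orthoester F4. Ac2O/pyridine/DMAP acetylates the 9β-hydroxyl, orthoester acetate F5. Aqueous acetic acid opens the orthoester with the known preference for the axial ester, giving the C2 acetate and the free equatorial C1 alcohol, hydroxy diacetate F6. Tigloyl chloride/DMAP/pyridine then acylates the only remaining secondary hydroxyl and gives 18.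

3. Step 7. Hydrogen may be delivered to the wrong face (cis ring fusion), or the C2=C3 enol ether may be over-reduced. The fallback sets out from 11 and returns at 12. Conjugate hydride reduction with stoichiometric [(Ph3P)CuH]6 in wet benzene/THF touches only the C6=C5–C4=O enone. The copper enolate should be protonated at C5 from the β face, anti to the axial C10 CH2OSi group. No compound outside the list is formed on the way (F0).

**Further compounds**

F1 | step 6 | ent-10, enantiomer of the TMS ether adduct (formed with 10 as the racemate, not isolated) | CC(C)(O)[C@H]1C[C@@H](O[Si](C)(C)C)[C@]2(CO[Si](c3ccccc3)(c3ccccc3)C(C)(C)C)C(=C1)C(=O)C=C(OC)C2=O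
F2 | step 6 | ent-11, enantiomer of the adduct (formed with 11 as the racemate, removed by chiral chromatography) | CC(C)(O)[C@H]1C[C@@H](O)[C@]2(CO[Si](c3ccccc3)(c3ccccc3)C(C)(C)C)C(=C1)C(=O)C=C(OC)C2=O
F0 | step 7 | none | none
F3 | step 10 | 14-(tert-butyldiphenylsilyloxy)-5βH-eudesm-3-ene-1α,2α,9β,11-tetrol | CC(C)(O)[C@@H]1C[C@H](O)[C@@]2(CO[Si](c3ccccc3)(c3ccccc3)C(C)(C)C)[C@H](C1)C(C)=C[C@H](O)[C@@H]2O
F4 | step 10 | 1α,2α-O-(1-methoxyethylidene) orthoester of F3 (orthoester carbon not defined) | CC(C)(O)[C@@H]1C[C@H](O)[C@@]2(CO[Si](c3ccccc3)(c3ccccc3)C(C)(C)C)[C@H](C1)C(C)=C[C@H](OC(C)(OC)O3)[C@@H]23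
F5 | step 10 | 9β-acetate of orthoester F4 | CC(C)(O)[C@@H]1C[C@H](OC(C)=O)[C@@]2(CO[Si](c3ccccc3)(c3ccccc3)C(C)(C)C)[C@H](C1)C(C)=C[C@H](OC(C)(OC)O3)[C@@H]23
F6 | step 10 | 2α,9β-diacetoxy-14-(tert-butyldiphenylsilyloxy)-5βH-eudesm-3-ene-1α,11-diol | CC(C)(O)[C@@H]1C[C@H](OC(C)=O)[C@@]2(CO[Si](c3ccccc3)(c3ccccc3)C(C)(C)C)[C@H](C1)C(C)=C[C@H](OC(C)=O)[C@@H]2O
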